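**Strategy.** Ring A (C1–C7) is the six-membered ring of (R)-carvone plus one carbon: the route rests on cutting C1–C2 and C1–C7. In one operation dibromocarbene adds to the C2=C7 silyl enol ether bond and the cyclopropane opens, enlarging the ring, forming both bonds to C1 and leaving C1 as a vinyl bromide beside the C2 ketone. The precursor is the bis(triethylsilyl) derivative of 3-hydroxydihydrocarvone, a tetrasubstituted enol ether whose C6 silyl ether is trans to isopropenyl; carvone supplies C4, the C6 oxygen, the C7 methyl and C11–C13. The bromide then takes the crotonoyl group; C7, C1, lactone ring B (C3), C2 and the angelate follow.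

Key step: step 4

Assumption: ring A locants (C1–C7; lactone C11–C13) are those of the target, α/β mean the lower/upper face with the C6 oxygen β, the diketone methine (ring A C1) of 12 and 13 is stereolabile and left undefined, and the stannane 9 and angelic acid are taken as commercial.

**Step 1**
Reactants: 1 (R)-carvone
Product: 2 (1R,4R,6R)-1-methyl-4-(prop-1-en-2-yl)-7-oxabicyclo[4.1.0]heptan-2-one (epoxide trans to isopropenyl)
Conditions: 30% H2O2, NaOH (cat.), MeOH, 0 °C
Reagents that add atoms: hydrogen peroxide, OO
Why: Weitz–Scheffer nucleophilic epoxidation touches only the enone, and hydroperoxide adds to the β-carbon anti to the isopropenyl group, which fixes the future C6 oxygen trans to the C4 branch.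

**Step 2**
Reactants: 2
Product: 3 (2R,3R,5R)-3-hydroxy-2-methyl-5-(prop-1-en-2-yl)cyclohexan-1-one
Conditions: PhSeSePh, NaBH4, EtOH; AcOH, 0 °C to rt
Reagents that add atoms: none
Why: Organoselenium-mediated reductive opening of the α,β-epoxy ketone cleaves only the Cα–O bond, so the carbinol centre keeps the epoxide configuration; the methyl-bearing centre (equatorial epimer expected) is erased in step 3.

**Step 3**
Reactants: 3
Product: 4 triethyl{[(3R,5R)-2-methyl-5-(prop-1-en-2-yl)-3-(triethylsilyloxy)cyclohex-1-en-1-yl]oxy}silane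
Conditions: Et3SiCl, NaI, Et3N, MeCN, rt to 40 °C
Reagents that add atoms: chlorotriethylsilane, CC[Si](Cl)(CC)CC
Why: Iodotriethylsilane formed in situ silylates the alcohol and, by equilibrating soft enolisation, should give the thermodynamic tetrasubstituted silyl enol ether without a free enolate, so β-elimination of the silyloxy group is avoided; no stereocentre is formed.

**Step 4**
Reactants: 4; 5 bromoform
Product: 7 (4R,6R)-2-bromo-3-methyl-6-(prop-1-en-2-yl)-4-(triethylsilyloxy)cyclohept-2-en-1-one, via dibromocyclopropane 6 (not isolated)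
Conditions: CHBr3 (1.2 equiv), KOtBu, pentane, −30 °C to rt; then PhMe, 80 °C
Reagents that add atoms: bromoform (5), BrC(Br)Br
Why: Dibromocarbene from α-elimination of bromoform cyclopropanates the electron-rich tetrasubstituted enol ether (a [2+1] addition, expected anti to the allylic silyloxy group); adduct 6 then loses bromide while the former C2–C7 bond opens in a disrotatory two-electron electrocyclic process pushed by the silyloxy oxygen, and bromide removes the triethylsilyl group to leave the 2-bromoenone. The closest known reaction type is the dihalocarbene ring expansion of cyclic silyl enol ethers to 2-halocycloalk-2-enones. Ring A is closed by one-carbon ring expansion, C1 being inserted between C2 and C7 (C1–C2 and C1–C7 formed, C2–C7 broken), not by end-to-end cyclisation. No stereocentre is created, since the two cyclopropane centres are lost on opening and C4 and C6 are untouched. The step needs chemoselectivity for the enol ether over the isopropenyl alkene, which the far higher nucleophilicity of the enol ether towards a slight excess of carbene should secure, and survival of the enol ether towards tert-butoxide, which the triethylsilyl group and cold heterogeneous conditions should secure.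

**Step 5**
Reactants: 7; 8 carbon monoxide; 9 (E)-tributyl(prop-1-en-1-yl)stannane
Product: 10 (4R,6R)-2-[(E)-but-2-enoyl]-3-methyl-6-(prop-1-en-2-yl)-4-(triethylsilyloxy)cyclohept-2-en-1-one
Conditions: Pd2(dba)3, AsPh3, LiCl, CO (3 atm), NMP, 60 °C
Reagents that add atoms: carbon monoxide (8), [C-]#[O+]; (E)-tributyl(prop-1-en-1-yl)stannane (9), C/C=C/[Sn](CCCC)(CCCC)CCCC
Why: Carbonylative Stille coupling: zerovalent palladium inserts into the activated C1–Br bond, CO insertion gives the acylpalladium species and the propenyl group is transferred from tin with retention of E geometry, CO pressure suppressing direct coupling; no stereocentre is formed.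

**Step 6**
Reactants: 10
Product: 11 (4R,6R)-2-[(E)-but-2-enoyl]-4-hydroxy-3-methyl-6-(prop-1-en-2-yl)cyclohept-2-en-1-one
Conditions: HF·pyridine, pyridine, THF, 0 °C
Reagents that add atoms: none
Why: Buffered fluoride cleavage of the labile secondary triethylsilyl ether frees the C6 hydroxyl that must direct step 7, without touching the enedione or the alkenes.

**Step 7**
Reactants: 11
Product: 12 (3R,4R,6R)-2-[(E)-but-2-enoyl]-4-hydroxy-3-methyl-6-(prop-1-en-2-yl)cycloheptan-1-one (7α-methyl; diketone methine stereolabile)
Conditions: Me4NBH(OAc)3, AcOH, MeCN, −30 to 0 °C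
Reagents that add atoms: none
Why: Proposed new method: the free C6 hydroxyl should exchange onto boron to give an alkoxy(diacetoxy)borohydride that can reach only C7 of the doubly activated C1=C7 bond (five-centre transition state), so hydride is delivered on the β face, setting C7 with hydrogen cis to the C6 oxygen and methyl trans, the face that external reductants (which add anti to the C6 substituent) do not reach; the reagent is too weak a hydride donor to reduce the ketones or the crotonyl alkene on its own, which secures chemoselectivity; the closest known reaction type is the hydroxyl-directed Saksena–Evans triacetoxyborohydride reduction of β-hydroxy ketones, extended here from a carbonyl to the β-carbon of an alkylidene 1,3-diketone.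

**Step 8**
Reactants: 12
Product: 13 (3R,4R,6R)-2-[(E)-but-2-enoyl]-4-[(tert-butyldimethylsilyl)oxy]-3-methyl-6-(prop-1-en-2-yl)cycloheptan-1-one
Conditions: TBSCl, imidazole, DMF, rt
Reagents that add atoms: tert-butylchlorodimethylsilane, CC(C)(C)[Si](C)(C)Cl
Why: Standard silylation of the only alcohol (any diketone enol silyl ether hydrolyses on work-up) puts a robust, bulky group on the C6 oxygen for the steps up to the final deprotection.

**Step 9**
Reactants: 13
Product: 14 (2S,3S,4R,6R)-2-[(E)-but-2-enoyl]-4-[(tert-butyldimethylsilyl)oxy]-2-hydroxy-3-methyl-6-(prop-1-en-2-yl)cycloheptan-1-one (1α-OH; 1β-crotonoyl)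
Conditions: KHMDS, THF, −78 °C; 2-(phenylsulfonyl)-3-phenyloxaziridine, −78 to −40 °C; AcOH
Reagents that add atoms: 2-(phenylsulfonyl)-3-phenyloxaziridine, O=S(=O)(c1ccccc1)N1OC1c1ccccc1
Why: N-Sulfonyloxaziridine hydroxylation of the potassium enolate of the 1,3-diketone (the only acidic C–H; the reagent does not epoxidise alkenes) sets C1, the oxidant having to choose between the face next to the axial C7 methyl and the face covered 1,3-syn-axially by the much larger C6 silyl ether and being expected to avoid the latter, so that OH enters α, cis to the C7 methyl.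

**Step 10**
Reactants: 14
Product: 15 (2S,3S,4R,6R)-2-[(E)-but-2-enoyl]-4-[(tert-butyldimethylsilyl)oxy]-2-hydroxy-6-(3-hydroxyprop-1-en-2-yl)-3-methylcycloheptan-1-one
Conditions: SeO2 (cat.), tBuOOH, CH2Cl2, rt
Reagents that add atoms: tert-butyl hydroperoxide, CC(C)(C)OO
Why: Catalytic SeO2 allylic oxidation (ene reaction, then [2,3]-shift) hydroxylates the methyl group of the electron-rich 1,1-disubstituted alkene in preference to the hindered ring methine and the electron-poor crotonyl unit; no stereocentre is formed.

**Step 11**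
Reactants: 15
Product: 17 acrylic acid (CH2OH of 15 oxidised to CO2H; stereocentres as in 14), via enal 16 (not isolated)
Conditions: TEMPO (cat.), PhI(OAc)2, CH2Cl2, rt; then NaClO2, NaH2PO4, 2-methylbut-2-ene, tBuOH/H2O
Reagents that add atoms: sodium chlorite, [Na+].[O-]Cl=O
Why: TEMPO/PhI(OAc)2 oxidises only the primary allylic alcohol (the tertiary C1 hydroxyl is inert) and Pinnick oxidation takes the 2-substituted acrolein to the acrylic acid without touching alkenes or ketones.

**Step 12**
Reactants: 17
Product: 18 ring A keto lactone (C2=O; 1α-OH; 1β-crotonoyl; 3α,4α-cis-fused α-methylene lactone ring B; 6β-OTBS; 7α-CH3)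
Conditions: PhI(OH)OTs, CH2Cl2, 40 °C
Reagents that add atoms: none
Why: Hypervalent-iodine lactonisation of a 5-oxo acid: the C2 ketone can enolise only towards C3 (C1 is quaternary), the trivalent iodine electrophile should bond to C3 anti to the C4 side chain, and the carboxylate displaces iodobenzene with inversion, so the C3–O bond forms α, cis to C4–C11.

**Step 13**
Reactants: 18
Product: 19 ring A diol lactone (as 18 with C2 β-OH in place of the ketone)
Conditions: Me4NBH(OAc)3, AcOH, MeCN, −30 °C
Reagents that add atoms: none
Why: Saksena–Evans hydroxyl-directed reduction: the tertiary C1 hydroxyl binds boron and delivers hydride to the adjacent, acyloxy-activated C2 ketone on its own α face, giving the C2 alcohol β (trans to the C1 hydroxyl and to the C3 oxygen), while the less electrophilic conjugated crotonyl ketone and the methylene lactone should not be reduced by this mild reagent.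

**Step 14**
Reactants: 19; 20 angelic acid
Product: 21 C2 angelate of 19 (6β-OTBS retained)
Conditions: 20, 2,4,6-Cl3C6H2COCl, Et3N, PhMe, rt; then 19, 80 °C
Reagents that add atoms: angelic acid (20), C/C=C(/C)C(=O)O
Why: Yamaguchi-type esterification through the preformed mixed anhydride, without a nucleophilic amine catalyst, should keep the Z geometry, and only the secondary C2 hydroxyl reacts because the C1 hydroxyl is tertiary and the C6 oxygen is silylated.

**Step 15**
Reactants: 21
Product: 22 CNP0149130.1 (ring A: 1S,2S,3R,4S,6R,7S)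
Conditions: HF·pyridine, THF, 0 °C to rt
Reagents that add atoms: none
Why: Acidic fluoride desilylation frees the C6 hydroxyl under non-basic conditions that avoid acyl migration, retro-aldol cleavage and Z-to-E isomerisation of the angelate.

**Compound list**

1 | (R)-carvone | CC1=CC[C@@H](C(C)=C)CC1=O | starting material
2 | (1R,4R,6R)-1-methyl-4-(prop-1-en-2-yl)-7-oxabicyclo[4.1.0]heptan-2-one | O=C1C[C@H](C(C)=C)C[C@H]2O[C@@]12C | intermediate
3 | (2R,3R,5R)-3-hydroxy-2-methyl-5-(prop-1-en-2-yl)cyclohexan-1-one | O=C1C[C@H](C(C)=C)C[C@@H](O)[C@H]1C | intermediate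
4 | triethyl{[(3R,5R)-2-methyl-5-(prop-1-en-2-yl)-3-(triethylsilyloxy)cyclohex-1-en-1-yl]oxy}silane | CC[Si](CC)(CC)OC1=C(C)[C@H](O[Si](CC)(CC)CC)C[C@@H](C(C)=C)C1 | intermediate
5 | bromoform | BrC(Br)Br | starting material
6 | 7,7-dibromo-1-methyl-4-(prop-1-en-2-yl)-2,6-bis(triethylsilyloxy)bicyclo[4.1.0]heptane (CBr2 bridge anti to the C2 silyloxy group) | CC[Si](CC)(CC)O[C@@]12C[C@H](C(C)=C)C[C@@H](O[Si](CC)(CC)CC)[C@]1(C)C2(Br)Br | intermediate
7 | (4R,6R)-2-bromo-3-methyl-6-(prop-1-en-2-yl)-4-(triethylsilyloxy)cyclohept-2-en-1-one | O=C1C[C@H](C(C)=C)C[C@@H](O[Si](CC)(CC)CC)C(C)=C1Br | intermediate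
8 | carbon monoxide | [C-]#[O+] | starting material
9 | (E)-tributyl(prop-1-en-1-yl)stannane | C/C=C/[Sn](CCCC)(CCCC)CCCC | starting material
10 | (4R,6R)-2-[(E)-but-2-enoyl]-3-methyl-6-(prop-1-en-2-yl)-4-(triethylsilyloxy)cyclohept-2-en-1-one | O=C1C[C@H](C(C)=C)C[C@@H](O[Si](CC)(CC)CC)C(C)=C1C(=O)/C=C/C | intermediate
11 | (4R,6R)-2-[(E)-but-2-enoyl]-4-hydroxy-3-methyl-6-(prop-1-en-2-yl)cyclohept-2-en-1-one | O=C1C[C@H](C(C)=C)C[C@@H](O)C(C)=C1C(=O)/C=C/C | intermediate
12 | (3R,4R,6R)-2-[(E)-but-2-enoyl]-4-hydroxy-3-methyl-6-(prop-1-en-2-yl)cycloheptan-1-one (C2 methine stereolabile) | O=C1C[C@H](C(C)=C)C[C@@H](O)[C@H](C)C1C(=O)/C=C/C | intermediate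
13 | (3R,4R,6R)-2-[(E)-but-2-enoyl]-4-[(tert-butyldimethylsilyl)oxy]-3-methyl-6-(prop-1-en-2-yl)cycloheptan-1-one (C2 methine stereolabile) | O=C1C[C@H](C(C)=C)C[C@@H](O[Si](C)(C)C(C)(C)C)[C@H](C)C1C(=O)/C=C/C | intermediate
14 | (2S,3S,4R,6R)-2-[(E)-but-2-enoyl]-4-[(tert-butyldimethylsilyl)oxy]-2-hydroxy-3-methyl-6-(prop-1-en-2-yl)cycloheptan-1-one | O=C1C[C@H](C(C)=C)C[C@@H](O[Si](C)(C)C(C)(C)C)[C@H](C)[C@@]1(O)C(=O)/C=C/C | intermediate
15 | (2S,3S,4R,6R)-2-[(E)-but-2-enoyl]-4-[(tert-butyldimethylsilyl)oxy]-2-hydroxy-6-(3-hydroxyprop-1-en-2-yl)-3-methylcycloheptan-1-one | O=C1C[C@H](C(CO)=C)C[C@@H](O[Si](C)(C)C(C)(C)C)[C@H](C)[C@@]1(O)C(=O)/C=C/C | intermediate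
16 | enal: 15 with CH2OH oxidised to CHO | O=C1C[C@H](C(C=O)=C)C[C@@H](O[Si](C)(C)C(C)(C)C)[C@H](C)[C@@]1(O)C(=O)/C=C/C | intermediate
17 | acrylic acid: 15 with CH2OH oxidised to CO2H | O=C1C[C@H](C(C(=O)O)=C)C[C@@H](O[Si](C)(C)C(C)(C)C)[C@H](C)[C@@]1(O)C(=O)/C=C/C | intermediate
18 | ring A keto lactone (C2=O; 1α-OH; 1β-crotonoyl; 3α,4α-cis-fused α-methylene lactone; 6β-OTBS; 7α-CH3) | C=C1C(=O)O[C@@H]2[C@H]1C[C@@H](O[Si](C)(C)C(C)(C)C)[C@H](C)[C@@](O)(C(=O)/C=C/C)C2=O | intermediate
19 | ring A diol lactone (18 with 2β-OH) | C=C1C(=O)O[C@@H]2[C@H]1C[C@@H](O[Si](C)(C)C(C)(C)C)[C@H](C)[C@@](O)(C(=O)/C=C/C)[C@H]2O | intermediate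
20 | angelic acid, (Z)-2-methylbut-2-enoic acid | C/C=C(/C)C(=O)O | starting material
21 | 2β-angelate of 19 (6β-OTBS) | C=C1C(=O)O[C@@H]2[C@H]1C[C@@H](O[Si](C)(C)C(C)(C)C)[C@H](C)[C@@](O)(C(=O)/C=C/C)[C@H]2OC(=O)/C(C)=C\C | intermediate
22 | CNP0149130.1 (ring A: 1α-OH, 1β-crotonoyl, 2β-angelate, 3α,4α-cis lactone, 6β-OH, 7α-CH3) | C=C1C(=O)O[C@@H]2[C@H]1C[C@@H](O)[C@H](C)[C@@](O)(C(=O)/C=C/C)[C@H]2OC(=O)/C(C)=C\C | target

**Step count.** Total: 15 steps. Longest linear sequence: 15 steps (1 to 22).

**Steps most likely to fail**

1. Step 7 (Proposed new method). The alkoxyborohydride may fail to transfer hydride to the hindered tetrasubstituted β-carbon, or slow intermolecular reduction of a carbonyl may take over, so that conversion or delivery on the β face is lost. The fallback uses known chemistry, sets out from 11 and returns at 12. The isopropenyl and crotonyl double bonds are masked as dibromides (Br2, CH2Cl2, −78 to 0 °C; the enedione alkene is too electron-poor to react) to give the tetrabromide F1. Hydroxyl-directed hydrogenation with [Ir(cod)(PCy3)(py)]PF6 under H2 in CH2Cl2 then adds hydrogen to C1=C7 from the face of the C6 hydroxyl to give the hydrogenated tetrabromide F2. Zinc in acetic acid removes both dibromides by anti elimination, which restores the isopropenyl group and the E crotonyl group and gives 12.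

2. Step 9. Facial selectivity may be poor or reversed: the oxidant may avoid the adjacent axial C7 methyl rather than the C6 silyl ether and give the C1 epimer. The fallback sets out from 13 and returns at 14, and applies if electrophiles prove to enter on the β face; oxygen is then brought in as a nucleophile with inversion. Chlorination of 13 with N-chlorosuccinimide gives the tertiary 1β-chloro diketone F3. SN2 displacement at this doubly carbonyl-activated centre with cesium formate and 18-crown-6 in DMF inverts C1 to the 1α-formate F4 (β-elimination is disfavoured because the C7 hydrogen is syn to chlorine). Mild methanolysis (NaHCO3, MeOH) gives 14.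

3. Step 4. tert-Butoxide may cleave the enol silyl ether, after which the enolate eliminates the β-silyloxy group back towards carvone; or the dibromocyclopropane may resist opening. The fallback sets out from 4 and returns at 10, using base-free carbene transfer and a chloride handle. Thermal decarboxylation of sodium trichloroacetate in refluxing DME adds dichlorocarbene to 4 to give the dichlorocyclopropane F5, which opens on further heating in toluene to the 2-chloroenone F6. Carbonylative Stille coupling of F6 with 9 under CO with Pd(PtBu3)2 in dioxane at 100 °C gives 10.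

**Further compounds**

F1 | step 7 | tetrabromide of 11 (isopropenyl and crotonyl C=C as vicinal dibromides; mixture at the bromine-bearing centres) | O=C1C[C@H](C(C)(Br)CBr)C[C@@H](O)C(C)=C1C(=O)C(Br)C(Br)C
F2 | step 7 | hydrogenated tetrabromide (7β-H, 7α-CH3; diketone methine stereolabile) | O=C1C[C@H](C(C)(Br)CBr)C[C@@H](O)[C@H](C)C1C(=O)C(Br)C(Br)C
F3 | step 9 | 1β-chloro diketone from 13 | O=C1C[C@H](C(C)=C)C[C@@H](O[Si](C)(C)C(C)(C)C)[C@H](C)[C@]1(Cl)C(=O)/C=C/C
F4 | step 9 | 1α-formate of 14 | O=C1C[C@H](C(C)=C)C[C@@H](O[Si](C)(C)C(C)(C)C)[C@H](C)[C@@]1(OC=O)C(=O)/C=C/C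
F5 | step 4 | 7,7-dichloro analogue of 6 | CC[Si](CC)(CC)O[C@@]12C[C@H](C(C)=C)C[C@@H](O[Si](CC)(CC)CC)[C@]1(C)C2(Cl)Cl
F6 | step 4 | (4R,6R)-2-chloro-3-methyl-6-(prop-1-en-2-yl)-4-(triethylsilyloxy)cyclohept-2-en-1-one | O=C1C[C@H](C(C)=C)C[C@@H](O[Si](CC)(CC)CC)C(C)=C1Cl
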